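The reagent in the second phase is what you should watch in this flask: it meets the starting material after crossing into the reaction phase.

starting material 0.18 M; reagent in the second phase 0.126 M; protic impurity 0.0540 M; time 3.0 d; volume of the second phase over the first 0.25

    reagent in the reaction phase ⇌ reagent in the second phase, rate k1*([reagent in the reaction phase] - [reagent in the second phase]/K1) per volume of the first phase (K1 = 7.6, k1 = 0.053 h⁻¹)
    starting material + reagent in the reaction phase → target (k2 = 6.8 M⁻¹ h⁻¹)
    starting material + protic impurity → quenched substrate (k3 = 0.81 M⁻¹ h⁻¹)
    starting material + target → side product (k4 = 0.080 M⁻¹ h⁻¹)

- percentages count the starting material that a species holds: one side product counts as two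
- in the second phase: reagent in the second phase; everything else is in the first
- charges count per volume of the first phase; a concentration in a rate is the amount of a species over the volume of its own phase; every rate counts per litre of the first phase
- run time (flask): 3.0 d

- east: doubling the amount of reagent in the second phase, all else as stated
- north-west: doubling the transfer coefficient of step 1, all else as stated

- the target standing at 3.0 d, as a percentage of the starting material charged
- the change that raises the amount of target at 3.0 d, in percent of the starting material charged most ("none" if none brings more than 2 percentage points) (east / north-west / none)
- amount of target at 3.0 d, in percent of the starting material charged, after east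

Measure each rung of the ladder against the leak from the second phase. That leak has the time constant τ = partition ratio × volume ratio / transfer coefficient = 35.8 h, a half-life of 24.8 h. Reagent in the reaction phase has a half-life of 0.57 h at the charged starting material, far shorter than the leak, so I expect c(reagent in the reaction phase) to stay low, neglect back-flow in this reckoning, and take transfer as the rate-limiting step. Protic impurity has a half-life of 4.75 h at the charged starting material, also shorter than the leak, so I let it take its charge early. That leaves 0.126 M for target, a ceiling of 70.0%.

So the count to carry is the delivered reagent, the amount that has crossed by a given time, and my first answer for the target:

D = 0.126 M × (1 − exp(−3.0 d/τ)) = 0.109 M, or 60.6%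

The half-life of target by the side-product step, at the charged starting material, is 2.0 d, longer than the leak's but shorter than the run, so put that answer back in. On my reckoning the starting material on offer falls from 0.126 M to 0.0169 M, a mean of 0.0715 M, while target averages D/2; this round counts what the side-product step takes from target and leaves out what it takes from starting material:

loss = 0.080 M⁻¹ h⁻¹ × 0.0715 M × 0.0545 M × 3.0 d = 0.0224 M, so target = 48.1%

Doubling the charge delivers the 0.126 M on offer by 24.8 h, and the same reckoning gives 65.6%. Doubling the transfer coefficient delivers 0.124 M and gives 56.0%. I choose east, the higher.

The forecast gives 48% (43% to 53%), east, and 67% after it (60% to 73%), saying “Doubling the reagent charge removes the reagent shortfall”.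

The simulation gives 46.8%, then east with a gain of 19 percentage points against 7.6 points for north-west, and 65.5% after east.

In this flask, 18.3% of the second-phase charge stands at 3.00 d, so 0.103 M crossed, against my 0.109 M. Now take the neighbour flask, read at 40 h. My reckoning delivers 0.0847 M, leaves 0.0413 M of starting material on offer, and charges the side-product step 0.0113 M, which gives 40.8%. That neighbour flask holds 36.2% of the second-phase charge, so 0.0804 M crossed, and its target stands at 37.4%.

The constants were chosen freely; the flask was simulated.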